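## Analysis of the target

Target 23 is a 2-arylbenzofuran. Ring A (benzene) and ring B (furan) make up the benzofuran, which is joined through its C2 to C5 of a 2,2-dimethylchroman made of ring C (benzene) and ring D (dihydropyran). Ring A carries hydroxyls at C4 and C6 and a 2-methylbut-3-en-2-yl (1,1-dimethylallyl) group at C7; ring C carries a hydroxyl at C7. There is no stereocentre, since chroman C2 and the quaternary side-chain carbon each bear two methyl groups, so only constitution has to be controlled. The sensitive groups are three free phenols on electron-rich rings and a terminal vinyl group on a quaternary carbon next to the C6 hydroxyl, which acid would cyclise onto that oxygen and hydrogen would saturate; the last unmasking must therefore be neither acidic nor reductive. The difficulty is positional: on ring C the alkyl carbon C4 hangs on C4a, ortho to the carbon substituent at C5 and not between the two oxygens where prenylation of a 5-substituted resorcinol tends to go, and on ring A the tertiary allyl group sits at C7 between two oxygens, where direct alkylation would deliver the linear isomer. The strategy rests on the triad C8a (oxygen-bearing), C4a (CH2-bearing), C5 (carbon-bearing) of ring C, which is the arrangement of C4 (OH), C3a (lactone CH2) and C7a (carbonyl) in a 4-hydroxyphthalide. The lactone methylene can therefore become chroman C4, and the lactone carbonyl the carbon from which ring B is grown.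

## Retrosynthetic reasoning

**Unmasking (23 from 22).** No skeletal bond is cut. All three phenols of 23 are carried as silyl ethers in 22, because fluoride removes them without acid or hydrogen and so spares the vinyl group and its neighbouring hydroxyl.

**Ring B (22 from 19 and 11).** The C2=C3 and O1–C2 bonds of the furan are cut, giving the ring A phosphonium salt 19 and the ring C/D acid chloride 11. This cut splits the molecule into two halves of similar size, each holding one of the two positional problems. It delivers the benzofuran at its final oxidation level, and it uses the carboxyl carbon left by the chroman construction as benzofuran C2. The forward reaction has to acylate the one free phenol of 19 and then close the ring by an intramolecular Wittig reaction on the ester carbonyl. Only the oxygen lying between the benzylic carbon and the tertiary allyl group is free, so the furan can fuse in one sense only.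

**Activation of the acid (11 from 10 from 9).** These are functional group changes. The phenol of chroman acid 9 must be masked before the acid chloride is made, and the doubly silylated 10 allows the acid chloride to be formed without liberating acid.

**Ring D (9 from 5 and 6).** The chroman C3–C4 and O1–C2 bonds are cut in a retro-hetero-Diels–Alder sense, which leads to isobutene 6 and the ortho-quinone methide carboxylate 8. Intermediate 8 is a ring-opened valence form of 4,6-dihydroxyphthalide 5. The cut is made here because it turns the awkward placement of C4 into a consequence of where a lactone methylene sits, and because it closes ring D and frees the carboxyl handle in one operation. The forward reaction has to break the benzylic C–O bond of the lactone. In 5 that bond lies in the arene plane and is badly aligned for expulsion by the phenoxide, so the plan is to open the lactone hydrolytically in the flask to 7, whose benzylic C–O bond can rotate, and to generate 8 from there.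

**The phthalide (5 from 4 from 1 and 2).** The aryl–CH2 bond and the lactone C–O bond are cut. 3,5-Dimethoxybenzoic acid 1 is substituted by formaldehyde 2 at the position ortho to the carboxyl group, and the carboxyl group captures the new benzylic carbon as lactone 4 by way of 3. Ether cleavage then gives 5. The lactone is absent from the target and is built only to put one carbon ortho to the carboxyl group.

**The phosphonium salt (19 from 18 from 17).** The P–C bond is cut back to the ortho-hydroxybenzyl alcohol 18, which comes from salicylaldehyde 17 by hydride reduction.

**The tertiary allyl group (17 from 15).** The bond between ring A and the quaternary carbon is traced to a [3,3] shift of the O-prenyl ether 15 through dienone 16. Allyl inversion gives the branched group that direct alkylation cannot, and the formyl group occupies the other ortho position.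

**Differentiating the oxygens (15 from 13 and 14; 13 from 12).** The ether C–O bond is cut to the alcohol 14 and the chelated phenol 13. Compound 13 arises from purchased 2,4,6-trihydroxybenzaldehyde 12, whose formyl group holds back one hydroxyl by hydrogen bonding while the other two are silylated.

## Alternatives that were turned down

**Alternative 1:** The two C–C bonds at the quaternary side-chain carbon of ring A (to methyl and to vinyl) are disconnected, tracing that carbon to the carbonyl carbon of the aryl methyl ketone A1. In the forward key step a methyl Grignard reagent adds to the ketone of A1, and the alkoxide takes a carbonate group from a neighbouring oxygen and expels it. The resulting ortho-quinone methide then accepts a vinyl Grignard reagent in a 1,4-addition, giving phenol A2.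
- In its favour: this cascade is an established reaction type, runs cold, and sets the crowded quaternary carbon without a sigmatropic step. It avoids the ipso and para pathways and the high temperature of the Claisen step 8, and on that point it is stronger than the chosen route.
- Against it: it solves only the side chain of ring A. The position of C4 on ring C, which is the harder problem, is untouched, and the chroman half must still come from elsewhere. A2 also still lacks the carbon that becomes benzofuran C3, so a formylation and several protecting-group changes follow and the count for ring A is no shorter.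
- Comparison: the chosen strategy spends its one unprecedented step on ring D, reaches acid 9 in three steps, and accepts a conventional rearrangement for ring A.

**Alternative 2:** Ring C itself is disconnected at C8a–C4a and C5–C6, with ring D formed by the tether. In the forward key step the bis(silyloxy)diene–alkyne A3 is heated, undergoes intramolecular [4+2] cycloaddition, and aromatises by loss of silanol to give phenol A4 after work-up.
- In its favour: the tether dictates the fusion of rings C and D, so there is no positional doubt at all. On that certainty, and in forming two rings at once, it is stronger than the chosen key step.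
- Against it: the route is linear. The complete benzofuran with its acid-sensitive side chain has to be carried into A3. The diene is a hydrolytically fragile ketene acetal, and the dienophile is an alkyne conjugated to an electron-rich heteroarene, so diene and dienophile are electronically mismatched and a high temperature is needed, at which silyl shifts in the diene compete. The acetal protecting groups of A4 need acid for removal, next to the tertiary allyl group and its ortho oxygen.
- Comparison: the chosen strategy keeps the two halves separate until two steps from the end, builds ring D from bulk chemicals, and ends with fluoride only.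

**Alternative 3:** Benzofuran C3–C3a is disconnected as the result of a 1,2-aryl shift, so that ring B derives from the six-membered pyranone of flavanone A5. In the forward key step a diacetoxyiodoarene and strong acid in an orthoformate convert A5 to its enol ether, iodinate C3 and cause ring A to migrate from the carbonyl carbon to C3, giving the ring-contracted ester A6.
- In its favour: flavanones are assembled by robust aldol and oxa-Michael chemistry, and the oxidative ring contraction is a known reaction type. Its precedent is better than that of the chosen key step.
- Against it: the ester carbon must afterwards be excised and the dihydrofuran dehydrogenated, and two stereocentres are made only to be destroyed. The acidic, oxidising conditions force methyl and benzyl ethers, whose removal by Lewis acid or hydrogenolysis endangers the vinyl group. The tertiary allyl group is absent from A6 and would have to be added later on a benzofuran in which C5 and C7 both flank the C6 oxygen. The aryl group of A5 is the same 5-substituted chroman whose regiochemistry is the central problem, so this plan presupposes its solution.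
- Comparison: the chosen strategy solves that problem directly and reaches the benzofuran at the correct oxidation level in one operation.

Key step: step 3

Remark on the chemistry: intermediates 7 and 8 are drawn as monopotassium carboxylates, although their phenols are partly ionised in the flask, and dienone 16 is a transient racemate.

## Route

Step 1
Reactants: 1 3,5-dimethoxybenzoic acid; 2 formaldehyde (37% aqueous)
Product: 4 4,6-dimethoxy-2-benzofuran-1(3H)-one (4,6-dimethoxyphthalide), via hydroxymethyl acid 3 (not isolated)
Conditions: conc. HCl, AcOH, 90 °C
Reagents that add atoms: none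
Why: Blanc-type hydroxymethylation under chloromethylation conditions should occur at C2 of 1, which is ortho to one methoxyl, para to the other and less hindered than C4 between both; the neighbouring carboxyl group then closes the five-membered lactone, which also keeps the benzylic carbon from alkylating a second ring. Formaldehyde is kept near one equivalent to limit a second substitution at C7.

Step 2
Reactants: 4 4,6-dimethoxyphthalide
Product: 5 4,6-dihydroxy-2-benzofuran-1(3H)-one (4,6-dihydroxyphthalide)
Conditions: BBr3 (3.5 equiv), CH2Cl2, −78 °C to rt; then H2O, 50 °C
Reagents that add atoms: none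
Why: Lewis acid ether cleavage with BBr3 removes both aryl methyl groups; if the lactone is opened to a bromomethyl acid on the way, the warm aqueous work-up closes it again, so 5 is the expected product.

Step 3
Reactants: 5 4,6-dihydroxyphthalide; 6 2-methylpropene (isobutene)
Product: 9 7-hydroxy-2,2-dimethyl-3,4-dihydro-2H-chromene-5-carboxylic acid, via ring-opened potassium hydroxymethylbenzoate 7 (not isolated), via ortho-quinone methide carboxylate 8 (not isolated)
Conditions: K2CO3 (1.5 equiv), H2O/1,4-dioxane 1:1 (0.05 M), 90 °C, 1 h; then 6 (30 equiv), sealed autoclave, 140 °C, 12 h; vent; 2 M HCl to pH 2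
Reagents that add atoms: water, O
Why: Proposed new method: in 5 the CH2–O bond lies in the plane of ring C and cannot overlap with the phenoxide π system, so hot aqueous carbonate is used to open the lactone at the acyl carbon first, giving benzoate 7, in which the benzylic C–O bond can rotate into alignment. The phenoxide ortho to the CH2 group, assisted by the para hydroxyl, then expels hydroxide to give ortho-quinone methide 8, and the geometric constraint that disfavoured direct ionisation now slows recapture by the adjacent carboxylate (a 5-endo-trig closure), leaving time for a bimolecular trap. Isobutene 6, in large excess, adds across the O=C–C=CH2 unit in an inverse-electron-demand hetero-Diels–Alder reaction, an intermolecular [4+2] closure of ring D that forms C3–C4 and O1–C2 together and re-aromatises ring C. The closest known reaction type is the base- or heat-induced formation of ortho-quinone methides from ortho-hydroxybenzyl alcohols, esters or Mannich bases and their capture by alkenes to give chromans; the opening of phthalein lactones to quinone methide carboxylates in base is the nearest analogy for using a phthalide, which has not been shown as the precursor. Regioselectivity follows from polarity: the electrophilic methide carbon bonds to the CH2 terminus of 6 and the oxygen to the carbon that best bears positive charge, which fixes the 2,2-dimethyl pattern. Site selectivity is built into 5, because only the hydroxyl ortho to the CH2 group can complete a six-membered ring, while the para-quinone methide tautomer can only return by re-addition of water. The selectivity that has to be won is against C-alkylation of a second phenoxide ring by 8, and high dilution of 5 together with a high concentration of 6 is meant to secure it, while return to 7 or 5 merely recycles material. No stereocentre is formed, and acidification should give 9 as a bicarbonate-soluble acid, separable from relactonised 5.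

Step 4
Reactants: 9 7-hydroxy-2,2-dimethylchroman-5-carboxylic acid
Product: 10 tert-butyldimethylsilyl 7-[(tert-butyldimethylsilyl)oxy]-2,2-dimethyl-3,4-dihydro-2H-chromene-5-carboxylate
Conditions: TBSCl (2.5 equiv), imidazole (5 equiv), DMF, rt
Reagents that add atoms: tert-butyldimethylsilyl chloride, CC(C)(C)[Si](C)(C)Cl
Why: Silylation with TBSCl and imidazole caps the phenol as its silyl ether and the acid as its silyl ester; the ester is kept because it is the substrate of the next step.

Step 5
Reactants: 10 bis-silylated chroman acid
Product: 11 7-[(tert-butyldimethylsilyl)oxy]-2,2-dimethyl-3,4-dihydro-2H-chromene-5-carbonyl chloride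
Conditions: (COCl)2 (1.2 equiv), DMF (cat.), CH2Cl2, 0 °C to rt; evaporate, use crude
Reagents that add atoms: oxalyl chloride, O=C(Cl)C(=O)Cl
Why: Silyl esters are converted by oxalyl chloride and catalytic DMF (Vilsmeier-type chloroiminium activation) into acid chlorides with loss of the silyl chloride and without HCl, so the aryl silyl ether should survive.

Step 6
Reactants: 12 2,4,6-trihydroxybenzaldehyde
Product: 13 2-hydroxy-4,6-bis[(triisopropylsilyl)oxy]benzaldehyde
Conditions: TIPSCl (2.1 equiv), imidazole (4 equiv), DMF, 0 °C to rt
Reagents that add atoms: triisopropylsilyl chloride, CC(C)[Si](Cl)(C(C)C)C(C)C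
Why: Selective silylation: the 4-hydroxyl is the most acidic and least hindered, and once one ortho hydroxyl is silylated the last one is locked in a hydrogen bond to the formyl oxygen, so the bulky silyl chloride should stop at bis-ether 13.

Step 7
Reactants: 13 2-hydroxy-4,6-bis[(triisopropylsilyl)oxy]benzaldehyde; 14 3-methylbut-2-en-1-ol
Product: 15 2-[(3-methylbut-2-en-1-yl)oxy]-4,6-bis[(triisopropylsilyl)oxy]benzaldehyde
Conditions: PPh3 (1.3 equiv), DIAD (1.3 equiv), THF, 0 °C to rt
Reagents that add atoms: none
Why: Mitsunobu etherification of the acidic, chelated phenol with the primary allylic alcohol 14 should give the unrearranged O-prenyl ether under neutral conditions, which spare the aryl silyl ethers that a carbonate-mediated alkylation might cleave.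

Step 8
Reactants: 15 O-prenyl ether
Product: 17 2-hydroxy-3-(2-methylbut-3-en-2-yl)-4,6-bis[(triisopropylsilyl)oxy]benzaldehyde, via dienone 16 (not isolated)
Conditions: N,N-diethylaniline, 190 °C, sealed tube, argon
Reagents that add atoms: none
Why: Aromatic Claisen rearrangement ([3,3]-sigmatropic shift): the dimethyl-substituted allyl terminus bonds to C3, the only unsubstituted ortho carbon, giving dienone 16, which tautomerises to the phenol with help from the amine solvent and the hydrogen bond to the formyl group; allyl inversion delivers the 2-methylbut-3-en-2-yl group. The bulky silyl ethers on both sides of C5 should hinder a following Cope shift to that carbon.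

Step 9
Reactants: 17 2-hydroxy-3-(2-methylbut-3-en-2-yl)-4,6-bis[(triisopropylsilyl)oxy]benzaldehyde
Product: 18 2-(hydroxymethyl)-6-(2-methylbut-3-en-2-yl)-3,5-bis[(triisopropylsilyl)oxy]phenol
Conditions: NaBH4 (1.5 equiv), THF/MeOH 4:1, 0 °C; pH 7 buffer
Reagents that add atoms: none
Why: Borohydride reduction of the aldehyde to the benzylic alcohol leaves the alkene and the aryl silyl ethers untouched; the reaction is kept cold and worked up at neutral pH because the electron-rich ortho-hydroxybenzyl alcohol ionises easily, and 18 is used at once.

Step 10
Reactants: 18 2-(hydroxymethyl)-6-(2-methylbut-3-en-2-yl)-3,5-bis[(triisopropylsilyl)oxy]phenol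
Product: 19 {2-hydroxy-3-(2-methylbut-3-en-2-yl)-4,6-bis[(triisopropylsilyl)oxy]benzyl}triphenylphosphonium bromide
Conditions: PPh3·HBr (1.05 equiv), MeCN, rt
Reagents that add atoms: triphenylphosphine hydrobromide, [Br-].[PH+](c1ccccc1)(c1ccccc1)c1ccccc1
Why: Under the mild acid the ortho-hydroxybenzyl alcohol ionises to a benzylic cation (protonated ortho-quinone methide) that PPh3 captures in an SN1-type substitution, the standard entry to (2-hydroxybenzyl)phosphonium salts; the acid is too weak to add to the vinyl group at room temperature.

Step 11
Reactants: 19 ring A phosphonium bromide; 11 chroman acid chloride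
Product: 22 2-{7-[(tert-butyldimethylsilyl)oxy]-2,2-dimethylchroman-5-yl}-7-(2-methylbut-3-en-2-yl)-4,6-bis[(triisopropylsilyl)oxy]-1-benzofuran, via acyloxy phosphonium salt 20 (not isolated), via ester ylide 21 (not isolated)
Conditions: 11 (1.05 equiv), Et3N (3.5 equiv), DMAP (0.1 equiv), toluene, 0 °C to rt, then 110 °C
Reagents that add atoms: none
Why: O-Acylation of the phenoxide by 11 gives ester salt 20; Et3N then forms ylide 21, which attacks the neighbouring ester carbonyl in an intramolecular Wittig reaction (five-membered ring closure with loss of Ph3PO) to form C2=C3 of ring B. Only the oxygen between the benzylic carbon and the tertiary allyl group is free, so the furan can fuse in one orientation only.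

Step 12
Reactants: 22 tris-silylated benzofuran
Product: 23 2-(7-hydroxy-2,2-dimethyl-3,4-dihydro-2H-chromen-5-yl)-7-(2-methylbut-3-en-2-yl)-1-benzofuran-4,6-diol (target, CNP0300714.0)
Conditions: TBAF (4 equiv), AcOH (4 equiv), THF, 0 °C to rt, argon
Reagents that add atoms: none
Why: Fluoride cleaves the three aryl silyl ethers through Si–F bond formation; the AcOH buffer protects the liberated polyphenoxide from oxidation, and the conditions are neither acidic enough to cyclise the allyl group onto the C6 hydroxyl nor reductive.

## Compound list

1 | 3,5-dimethoxybenzoic acid | COc1cc(OC)cc(C(=O)O)c1 | starting material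
2 | formaldehyde | C=O | starting material
3 | 2-(hydroxymethyl)-3,5-dimethoxybenzoic acid | COc1cc(OC)c(CO)c(C(=O)O)c1 | intermediate (not isolated)
4 | 4,6-dimethoxy-2-benzofuran-1(3H)-one | O=C1OCc2c(OC)cc(OC)cc12 | intermediate
5 | 4,6-dihydroxy-2-benzofuran-1(3H)-one | O=C1OCc2c(O)cc(O)cc12 | intermediate
6 | 2-methylpropene | C=C(C)C | starting material
7 | potassium 3,5-dihydroxy-2-(hydroxymethyl)benzoate | [K+].[O-]C(=O)c1cc(O)cc(O)c1CO | intermediate (not isolated)
8 | potassium 3-hydroxy-6-methylidene-5-oxocyclohexa-1,3-diene-1-carboxylate | [K+].[O-]C(=O)C1=CC(O)=CC(=O)C1=C | intermediate (not isolated)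
9 | 7-hydroxy-2,2-dimethyl-3,4-dihydro-2H-chromene-5-carboxylic acid | O=C(O)c1cc(O)cc2OC(C)(C)CCc12 | intermediate
10 | tert-butyldimethylsilyl 7-[(tert-butyldimethylsilyl)oxy]-2,2-dimethyl-3,4-dihydro-2H-chromene-5-carboxylate | CC(C)(C)[Si](C)(C)OC(=O)c1cc(O[Si](C)(C)C(C)(C)C)cc2OC(C)(C)CCc12 | intermediate
11 | 7-[(tert-butyldimethylsilyl)oxy]-2,2-dimethyl-3,4-dihydro-2H-chromene-5-carbonyl chloride | O=C(Cl)c1cc(O[Si](C)(C)C(C)(C)C)cc2OC(C)(C)CCc12 | intermediate
12 | 2,4,6-trihydroxybenzaldehyde | O=Cc1c(O)cc(O)cc1O | starting material
13 | 2-hydroxy-4,6-bis[(triisopropylsilyl)oxy]benzaldehyde | O=Cc1c(O)cc(O[Si](C(C)C)(C(C)C)C(C)C)cc1O[Si](C(C)C)(C(C)C)C(C)C | intermediate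
14 | 3-methylbut-2-en-1-ol | CC(C)=CCO | starting material
15 | 2-[(3-methylbut-2-en-1-yl)oxy]-4,6-bis[(triisopropylsilyl)oxy]benzaldehyde | O=Cc1c(OCC=C(C)C)cc(O[Si](C(C)C)(C(C)C)C(C)C)cc1O[Si](C(C)C)(C(C)C)C(C)C | intermediate
16 | 5-(2-methylbut-3-en-2-yl)-6-oxo-2,4-bis[(triisopropylsilyl)oxy]cyclohexa-1,3-diene-1-carbaldehyde (racemic) | O=CC1=C(O[Si](C(C)C)(C(C)C)C(C)C)C=C(O[Si](C(C)C)(C(C)C)C(C)C)C(C(C)(C)C=C)C1=O | intermediate (not isolated)
17 | 2-hydroxy-3-(2-methylbut-3-en-2-yl)-4,6-bis[(triisopropylsilyl)oxy]benzaldehyde | O=Cc1c(O)c(C(C)(C)C=C)c(O[Si](C(C)C)(C(C)C)C(C)C)cc1O[Si](C(C)C)(C(C)C)C(C)C | intermediate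
18 | 2-(hydroxymethyl)-6-(2-methylbut-3-en-2-yl)-3,5-bis[(triisopropylsilyl)oxy]phenol | OCc1c(O)c(C(C)(C)C=C)c(O[Si](C(C)C)(C(C)C)C(C)C)cc1O[Si](C(C)C)(C(C)C)C(C)C | intermediate
19 | {2-hydroxy-3-(2-methylbut-3-en-2-yl)-4,6-bis[(triisopropylsilyl)oxy]benzyl}triphenylphosphonium bromide | [Br-].C=CC(C)(C)c1c(O)c(C[P+](c2ccccc2)(c2ccccc2)c2ccccc2)c(O[Si](C(C)C)(C(C)C)C(C)C)cc1O[Si](C(C)C)(C(C)C)C(C)C | intermediate
20 | {2-({7-[(tert-butyldimethylsilyl)oxy]-2,2-dimethylchroman-5-carbonyl}oxy)-3-(2-methylbut-3-en-2-yl)-4,6-bis[(triisopropylsilyl)oxy]benzyl}triphenylphosphonium bromide | [Br-].C=CC(C)(C)c1c(OC(=O)c2cc(O[Si](C)(C)C(C)(C)C)cc3OC(C)(C)CCc23)c(C[P+](c2ccccc2)(c2ccccc2)c2ccccc2)c(O[Si](C(C)C)(C(C)C)C(C)C)cc1O[Si](C(C)C)(C(C)C)C(C)C | intermediate (not isolated)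
21 | 2-(2-methylbut-3-en-2-yl)-3,5-bis[(triisopropylsilyl)oxy]-6-[(triphenyl-λ5-phosphanylidene)methyl]phenyl 7-[(tert-butyldimethylsilyl)oxy]-2,2-dimethylchroman-5-carboxylate | C=CC(C)(C)c1c(OC(=O)c2cc(O[Si](C)(C)C(C)(C)C)cc3OC(C)(C)CCc23)c(C=P(c2ccccc2)(c2ccccc2)c2ccccc2)c(O[Si](C(C)C)(C(C)C)C(C)C)cc1O[Si](C(C)C)(C(C)C)C(C)C | intermediate (not isolated)
22 | 2-{7-[(tert-butyldimethylsilyl)oxy]-2,2-dimethylchroman-5-yl}-7-(2-methylbut-3-en-2-yl)-4,6-bis[(triisopropylsilyl)oxy]-1-benzofuran | C=CC(C)(C)c1c(O[Si](C(C)C)(C(C)C)C(C)C)cc(O[Si](C(C)C)(C(C)C)C(C)C)c2cc(-c3cc(O[Si](C)(C)C(C)(C)C)cc4c3CCC(C)(C)O4)oc12 | intermediate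
23 | 2-(7-hydroxy-2,2-dimethyl-3,4-dihydro-2H-chromen-5-yl)-7-(2-methylbut-3-en-2-yl)-1-benzofuran-4,6-diol | C=CC(C)(C)c1c(O)cc(O)c2cc(-c3cc(O)cc4c3CCC(C)(C)O4)oc12 | target

## Step count and risk

Total: 12 steps, in two branches of five steps each (steps 1–5 and steps 6–10) followed by two common steps. The longest linear sequence is 7 steps (steps 1–5, 11, 12 from 1, or steps 6–12 from 12).

**Step 3 (key step, bears the label "Proposed new method:").** The most likely failure is that the quinone methide is consumed by C-alkylation of a second phenoxide ring (the phenol–formaldehyde pathway) faster than the unactivated, gaseous alkene can add. Oligomers would then form in place of the chroman. A second possibility is that hydroxide loss from 7 is too slow below the temperature at which the salt degrades. The fallback uses known chemistry, sets out from 1 and returns at 9. It builds C4–C4a by cross-coupling and O1–C2 by ionic cyclisation, not by cycloaddition. Electrophilic bromination of 1 (NBS, MeCN) at the position used in step 1 should give 2-bromo-3,5-dimethoxybenzoic acid F1. B-alkyl Suzuki–Miyaura coupling of F1 (Pd(dppf)Cl2, aqueous K3PO4, THF, 65 °C) with 4-(9-borabicyclo[3.3.1]nonan-9-yl)-2-methylbutan-2-ol F2, made in the flask from 2-methylbut-3-en-2-ol and 9-BBN, should give 2-(3-hydroxy-3-methylbutyl)-3,5-dimethoxybenzoic acid F3. Hot 48% HBr in AcOH then cleaves both methyl ethers and closes the chroman through the tertiary cation, delivering 9.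

**Step 8.** The allyl group may migrate to the formyl-bearing ortho carbon and then move on by a Cope shift to C5 or drive out the formyl group. Crowding by the neighbouring silyl ether may also slow the desired shift until thermal loss of the allyl group takes over. The fallback redesigns the rearrangement substrate, not the conditions; it sets out from 12 and returns at 17. Mitsunobu etherification of 12 with 14 at the unchelated 4-hydroxyl should give 2,6-dihydroxy-4-[(3-methylbut-2-en-1-yl)oxy]benzaldehyde F4. In F4 both ortho carbons are equivalent and unsubstituted, the para carbon carries the formyl group and no silyl group is present, so heating in N,N-diethylaniline should give 2,4,6-trihydroxy-3-(2-methylbut-3-en-2-yl)benzaldehyde F5. Silylation (TIPSCl, imidazole) should then take the 4- and 6-hydroxyls and leave the hydroxyl that is both chelated and flanked by the quaternary carbon, giving 17.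

**Step 11.** O-Acylation of a phenoxide flanked by the phosphonium-bearing methylene and the quaternary carbon may be slow. The ylide carbon could then be acylated by a second molecule of 11, which leads to 3-aroylbenzofurans, or the acid chloride could be lost to hydrolysis. The fallback sets out from 17 (with 11) and returns at 22, and it also bypasses 18 and 19. The sodium phenoxide of 17 (NaH, THF) is acylated by 11 without a competing carbon nucleophile, to give 2-formyl-6-(2-methylbut-3-en-2-yl)-3,5-bis[(triisopropylsilyl)oxy]phenyl 7-[(tert-butyldimethylsilyl)oxy]-2,2-dimethylchroman-5-carboxylate F6. Intramolecular reductive carbonyl–ester coupling with low-valent titanium (TiCl3, Zn dust, DME, reflux, high dilution; McMurry type) should then join the formyl and ester carbons to give 22.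

## Further compounds

F1 | step 3 | 2-bromo-3,5-dimethoxybenzoic acid | COc1cc(OC)c(Br)c(C(=O)O)c1
F2 | step 3 | 4-(9-borabicyclo[3.3.1]nonan-9-yl)-2-methylbutan-2-ol | CC(C)(O)CCB1C2CCCC1CCC2
F3 | step 3 | 2-(3-hydroxy-3-methylbutyl)-3,5-dimethoxybenzoic acid | COc1cc(OC)c(CCC(C)(C)O)c(C(=O)O)c1
F4 | step 8 | 2,6-dihydroxy-4-[(3-methylbut-2-en-1-yl)oxy]benzaldehyde | O=Cc1c(O)cc(OCC=C(C)C)cc1O
F5 | step 8 | 2,4,6-trihydroxy-3-(2-methylbut-3-en-2-yl)benzaldehyde | O=Cc1c(O)cc(O)c(C(C)(C)C=C)c1O
F6 | step 11 | 2-formyl-6-(2-methylbut-3-en-2-yl)-3,5-bis[(triisopropylsilyl)oxy]phenyl 7-[(tert-butyldimethylsilyl)oxy]-2,2-dimethylchroman-5-carboxylate | C=CC(C)(C)c1c(OC(=O)c2cc(O[Si](C)(C)C(C)(C)C)cc3OC(C)(C)CCc23)c(C=O)c(O[Si](C(C)C)(C(C)C)C(C)C)cc1O[Si](C(C)C)(C(C)C)C(C)C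
A1 | alternative 1 | di-tert-butyl 2-acetyl-5-[(tert-butyldimethylsilyl)oxy]-1,3-phenylene bis(carbonate) | CC(=O)c1c(OC(=O)OC(C)(C)C)cc(O[Si](C)(C)C(C)(C)C)cc1OC(=O)OC(C)(C)C
A2 | alternative 1 | tert-butyl 5-[(tert-butyldimethylsilyl)oxy]-3-hydroxy-2-(2-methylbut-3-en-2-yl)phenyl carbonate | C=CC(C)(C)c1c(O)cc(O[Si](C)(C)C(C)(C)C)cc1OC(=O)OC(C)(C)C
A3 | alternative 2 | 4,6-bis(methoxymethoxy)-7-(2-methylbut-3-en-2-yl)-2-(5-methyl-5-{[1,3-bis(trimethylsilyloxy)buta-1,3-dien-1-yl]oxy}hex-1-yn-1-yl)-1-benzofuran | C=C(O[Si](C)(C)C)C=C(O[Si](C)(C)C)OC(C)(C)CCC#Cc1cc2c(OCOC)cc(OCOC)c(C(C)(C)C=C)c2o1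
A4 | alternative 2 | 5-[4,6-bis(methoxymethoxy)-7-(2-methylbut-3-en-2-yl)-1-benzofuran-2-yl]-2,2-dimethylchroman-7-ol | C=CC(C)(C)c1c(OCOC)cc(OCOC)c2cc(-c3cc(O)cc4OC(C)(C)CCc34)oc12
A5 | alternative 3 | 7-(benzyloxy)-5-methoxy-2-(7-methoxy-2,2-dimethylchroman-5-yl)chroman-4-one (racemic) | O=C1CC(c2cc(OC)cc3OC(C)(C)CCc23)Oc2cc(OCc3ccccc3)cc(OC)c12
A6 | alternative 3 | methyl trans-6-(benzyloxy)-4-methoxy-2-(7-methoxy-2,2-dimethylchroman-5-yl)-2,3-dihydro-1-benzofuran-3-carboxylate (racemic) | COC(=O)[C@H]1[C@H](c2cc(OC)cc3OC(C)(C)CCc23)Oc2cc(OCc3ccccc3)cc(OC)c12
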